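Slowness is what these runs show first. After a quick start, D in the larch run falls from 19.2 % at 2.00 h to 13.0 % at 3.00 h, and larch and cedar both read near 37.7 % at 0.417 h, though c(D) differs between them.

| setting | larch | cedar | flask |
|---|---|---|---|
| D | 0.20 M | 0.45 M | 0.30 M |
| J | 1.05 equiv | 1.05 equiv | 1.05 equiv |
| remark | run made earlier | run made earlier |  |
| time |  |  | 4.0 h |

| run | time / h | E / % | D / % |
|---|---|---|---|
| larch | 0.417 | 61.2 | 37.7 |
| larch | 1.33 | 74.2 | 25.8 |
| larch | 2.00 | 79.9 | 19.2 |
| larch | 3.00 | 84.1 | 13.0 |
| larch | 5.00 | 90.6 | 7.6 |
| cedar | 0.417 | 62.5 | 37.7 |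
| cedar | 0.667 | 66.8 | 31.6 |
| cedar | 1.33 | 73.9 | 24.0 |
| cedar | 2.50 | 83.4 | 15.0 |
| cedar | 5.00 | 90.6 | 6.1 |

(standard deviation of a reading: 0.5 percentage points)

- each molecule carries two end groups: a chain counts once for every two ends that are left, dead ends included; the units are half of the end groups of the two monomers charged
- the numbers in the tables scatter by 0.5 percentage points (one standard deviation)

- average number of monomer units in a chain (unreacted monomers counted as chains of one) at 4.0 h
- part of the D that has reacted at 4.0 h

Two chemists dispute the chain length in this flask at 4.0 h. Both accept the forecast's c of 90.3 % (range 89.3 % to 91.3 %).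

The first takes the balanced view. The charges are nearly equal and every D reacted makes a link, so dp is one over the fraction of D left, which gives 10.3.

The second counts instead. Let u, the units per D charged, be half the end groups of both monomers, 1.02. Each link joins two chains into one, so chains number u minus E, and dp is u over that difference, the Carothers count with the imbalance kept. With equal charges and E equal to the D reacted, u is one and this becomes the first chemist's formula, which is therefore the zero of the scale. But the last larch readings leave 1.8 percentage points of D in neither column, and the last cedar readings 3.3 points. The forecast reads this as “a slow side loss of D to dead ends” and gives dp 7.1, range 6.5 to 7.8.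

The flask gives dp 7.24 and c 90.6 %, so the second chemist's number stands.

    D + J ⇌ E + G (K = 1.45, k = 0.0202 L mol⁻¹ s⁻¹)
    G → Q (k = 4.45 × 10⁻⁴ s⁻¹)
    D → X (k = 7.18 × 10⁻⁶ s⁻¹)

With E at 88.3 %, u gives 7.24 in this flask. The balanced view keeps the early flask: at 0.400 h, D at 37.3 % gives 2.68 against the flask's 2.54. The neighbour charged with 1.80 equiv of J has u of 1.40 and E at 97.9 %, which gives 3.33; that neighbour's dp is 3.33. This flask is not at rest at 4.0 h, where its dp is 7.24. Left until 40.0 h, ten times that time, this flask has D at 0.00699 %, E at 96.7 %, and dp at 17.8.

All runs come from a simulation from invented constants; scatter was added.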